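The data were computed with made-up constants; scatter was added.

Keep the vessel closed, stirred and at one temperature, and read E against time.

| setting | north | east | south |
|---|---|---|---|
| Z | 0.200 M | 0.100 M | 0.200 M |
| time |  |  | 180 min |

| run | time / min | [E] / M |
|---|---|---|
| north run | 5.8 | 0.011 |
| north run | 12 | 0.021 |
| north run | 17 | 0.028 |
| north run | 23 | 0.041 |
| north run | 29 | 0.049 |
| north run | 34 | 0.055 |
| north run | 40 | 0.066 |
| north run | 46 | 0.075 |
| east run | 5.8 | 0.006 |
| east run | 12 | 0.007 |
| east run | 17 | 0.019 |
| east run | 23 | 0.024 |
| east run | 29 | 0.032 |
| east run | 34 | 0.033 |
| east run | 40 | 0.043 |
| east run | 46 | 0.048 |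

(standard deviation of a reading: 0.003 M)

- reaction order in [Z] at the outset, round the charge of the north run, defined at two percent of the Z turned into E (one fixed amount of E, the same in the runs compared)
- E in the south run at 180 min, as a share of the Z charged

- Overall: Z -> E.
- Constant volume, constant temperature.
- What is held in complexes is read along with the free species.
- An order is taken over about fifteen percent of the charge, up and down.

Begin with the bench rule: treat the flask as first order, so that one constant serves any charge, and freeze it. The north run at 46 min gives 0.0102 min⁻¹, the first-order constant that one E reading implies, ln(C/(C−E))/t with C the Z charged: call it the running constant kr. Frozen there, it puts the south run, charged like the north run, at 84.1 % by 180 min.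

The border shows in a ratio. The east run at 46 min, with half the charge, gives 0.0142 min⁻¹, a reading 1.39 times the north one, where a first-order flask gives a ratio of one. Read from these two runs as an order averaged over their first 46 min, my reckoning gives 0.524.

So let kr move for the south run. Use the north value until half of C is E, which takes 67.8 min; what has not become E then equals the east charge, so use the east value for the rest. My reckoning then puts E in the south run at 89.8 % of C by 180 min.

The forecast gives 0.45 (0.2 to 0.75) and 90 % (72 % to 98 %), reading the runs thus: “This points to saturation”. Its order is lower than my 0.524.

The flask gives an order of 0.57 and 91.8 %.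

    Z → J (0.05904 min⁻¹)
    J → E (0.01488 min⁻¹)
    2 Z ⇌ Z2, settled at all times (23.20 L mol⁻¹)
    Z → E (0.02526 min⁻¹)

Watch kr rather than one slope. In the south run it stands at 0.0139 min⁻¹ at 180 min, higher than the 0.0102 min⁻¹ read from the north run at 46 min, and the east run, with E at half its charge at 51.5 min, shows 0.0135 min⁻¹. The early order round the north charge stands below first because Z binds with itself into Z2 in a fast dimerisation: in the run without that binding, the order is 1.0 in place of 0.57.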